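(The constants come from no measurement; the result is computed.)

I start from the leftover: in this flask solid electrophile still lies undissolved at 30 h, and that leftover lets me reckon the rate without following the concentrations.

solid electrophile 11 mM; nucleophile 33.0 mM; buffer base 2.20 mM; buffer acid 3.30 mM; time 30 h

- part of the solid electrophile that has reacted (what has only dissolved counts as not reacted) at 30 h
- pH of the solution at 30 h

- acid is the free proton; pH is minus the decimal logarithm of its molar concentration
- given per volume of solution although it is solid: solid electrophile
- at the start none of the solid electrophile is in solution
- what has only dissolved of solid electrophile counts as not reacted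
- run time (flask): 30 h

    electrophile + nucleophile → acid + product + leaving group (k1 = 12 L mol⁻¹ h⁻¹)
    protonated nucleophile ⇌ nucleophile + acid, settled at all times (K2 = 2.0 × 10⁻⁵ M)
    buffer acid ⇌ buffer base + acid, settled at all times (K3 = 2.0 × 10⁻⁷ M)
    solid electrophile ⇌ electrophile, rate k4*(cs4 - [electrophile]) while solid is left; crystals form when [electrophile] > cs4 (cs4 = 4.8 mM, k4 = 0.017 h⁻¹)
    nucleophile ⇌ dormant form (K5 = 0.20, k5 = 0.039 h⁻¹)

With nothing yet in solution, the solid dissolves at its dissolution coefficient times its solubility, 0.0816 mM h⁻¹. Over 30 h that delivers at most 2.45 mM, less than the 11 mM charged, so solid remains and this ceiling holds throughout. Nucleophile at its charge removes dissolved electrophile at 0.396 h⁻¹, much faster than the 0.017 h⁻¹ of dissolution, so dissolution is the rate-limiting step and product forms as fast as electrophile arrives.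

Two things slow this. With a relaxation half-life of 2.96 h, short against the run, nucleophile moves towards its balance with the dormant form at 83.3% free; it takes longer than that half-life to get there, but I reckon with the balance from the start, which lowers the removal to 0.330 h⁻¹. Dissolved electrophile then narrows the gap to solubility, and the rate stands at a factor 0.951 of the ceiling; with nucleophile at its charge the factor is 0.959, so I leave out further nucleophile losses. Second, the rate needs about 2.88 h to build up, a factor 0.904 on the run. Together these give the dissolution reach, the product a flask makes by the end while solid remains, 2.10 mM, which is 19.1% of the charge.

The forecast says 19.2% (range 18.3% to 20%) and pH 6.1 (range 6 to 6.2), holding that “dissolution limits the rate”; its conversion is higher than mine.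

The simulation gives 18.9% reacted and pH 6.10; that conversion is 2.08 mM of product against my reach of 2.10 mM. At 30.0 h this flask makes electrophile 1.01 times as fast as it uses it up, each step taken net. The neighbour flask charged with 2.8 mM of solid electrophile, other charges and time held, ends with 16.6% of its charge still solid. The same reach, smaller than that charge, is 75.0% of it, and that neighbour flask gives 74.3%.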